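The route rests on a C1–C7 bond that the target lacks. Because the C2 arm on C3 and C7 on C6 lie on the same face of the 1,2-dioxane (O1, O2, C3–C6), C1 to C7 can be closed into a cycloheptadiene. Singlet oxygen then adds across C3 and C6 of that ring-locked s-cis diene and, in one operation, forms both C–O bonds, the dioxane ring and the cis C3/C6 relation, on the face opposite a cis-fused acetonide on C1/C7. The precursor is the 4,6-diethylcyclohepta-3,5-diene-1,7-diol acetonide 14, made from 2-deoxy-L-ribose. The C1–C7 bond is later cut oxidatively to give the acid arm and a C7 aldehyde for the side chain.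

Key step: step 9

Remark: every intermediate carries the target numbering (C1 carboxyl carbon to C14; ring O1, O2, C3–C6), and 2-(bromomethyl)but-1-ene (6) is taken as a purchasable reagent.

Step 1
Reactants: 1 2-deoxy-L-ribose
Product: 2 2-deoxy-3,4-O-isopropylidene-L-erythro-pentopyranose (lactol; both anomers)
Conditions: 2-methoxypropene, PPTS (cat.), EtOAc, 0 °C to rt
Reagents that add atoms: 2-methoxypropene, COC(C)=C
Why: Acid-catalysed acetal exchange on the pyranose form ties the cis-related sugar oxygens (the future C1 and C7 oxygens) into a cis-fused isopropylidene acetal and leaves the anomeric carbon as a latent aldehyde; no stereocentre is created.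

Step 2
Reactants: 2 2-deoxy-3,4-O-isopropylidene-L-erythro-pentopyranose
Product: 4 [(4S,5R)-5-allyl-2,2-dimethyl-1,3-dioxolan-4-yl]methanol, via open-chain hydroxy aldehyde 3 (not isolated)
Conditions: Ph3PCH3Br, KOtBu, THF, 0 °C to rt
Reagents that add atoms: methyltriphenylphosphonium bromide, C[P+](c1ccccc1)(c1ccccc1)c1ccccc1.[Br-]
Why: Wittig methylenation of the aldehyde tautomer that the lactol supplies under base turns C3 into a terminal vinyl carbon and frees the primary hydroxyl on the future C6, without touching a stereocentre.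

Step 3
Reactants: 4 [(4S,5R)-5-allyl-2,2-dimethyl-1,3-dioxolan-4-yl]methanol
Product: 5 (4R,5R)-5-allyl-2,2-dimethyl-1,3-dioxolane-4-carbaldehyde
Conditions: Dess–Martin periodinane, NaHCO3, CH2Cl2, 0 °C to rt; used crude
Reagents that add atoms: none
Why: Buffered Dess–Martin oxidation gives the aldehyde (future C6) under neutral conditions, which should prevent epimerisation of the α-alkoxy centre C7 to the trans-dioxolane.

Step 4
Reactants: 5 (4R,5R)-5-allyl-2,2-dimethyl-1,3-dioxolane-4-carbaldehyde; 6 2-(bromomethyl)but-1-ene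
Product: 8 1-[(4S,5R)-5-allyl-2,2-dimethyl-1,3-dioxolan-4-yl]-3-methylidenepentan-1-ol (both C6 epimers), via allylzinc bromide 7 (not isolated)
Conditions: Zn dust, THF/sat. aq. NH4Cl, 0 °C to rt
Reagents that add atoms: none
Why: Barbier allylation joins C5 to C6 and brings in C4 with its ethyl group as a 1,1-disubstituted alkene; the C6 carbinol configuration is irrelevant because step 6 oxidises it.

Step 5
Reactants: 8 1-[(4S,5R)-5-allyl-2,2-dimethyl-1,3-dioxolan-4-yl]-3-methylidenepentan-1-ol
Product: 9 (1R,7S)-4-ethylcyclohept-3-ene-1,6,7-triol 1,7-acetonide (target numbering; both C6 epimers)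
Conditions: second-generation Grubbs catalyst RuCl2(=CHPh)(PCy3)(H2IMes) (5 mol%), CH2Cl2 (5 mM), 40 °C
Reagents that add atoms: none
Why: Ring-closing metathesis of the vinyl group with the 1,1-disubstituted alkene closes the seven-membered carbocycle and forms the trisubstituted C3=C4 bond, whose cis geometry is enforced by the ring, so no Z-selective olefination is needed; the cis-fused dioxolane holds both chains on one side.

Step 6
Reactants: 9 (1R,7S)-4-ethylcyclohept-3-ene-1,6,7-triol 1,7-acetonide
Product: 10 (1R,7R)-4-ethyl-1,7-(isopropylidenedioxy)cyclohept-3-en-6-one (target numbering)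
Conditions: Dess–Martin periodinane, NaHCO3, CH2Cl2, 0 °C; used directly
Reagents that add atoms: none
Why: Dess–Martin oxidation of the secondary alcohol gives the β,γ-unsaturated ketone under buffered conditions that should neither epimerise C7 nor move the alkene into conjugation.

Step 7
Reactants: 10 (1R,7R)-4-ethyl-1,7-(isopropylidenedioxy)cyclohept-3-en-6-one
Product: 12 (1R,7R)-4-ethyl-1,7-(isopropylidenedioxy)cyclohepta-3,5-dien-6-yl trifluoromethanesulfonate, via potassium dienolate 11 (not isolated)
Conditions: KN(SiMe3)2, THF, −78 °C; then PhNTf2, −78 to 0 °C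
Reagents that add atoms: N-phenylbis(trifluoromethanesulfonimide), O=S(=O)(N(c1ccccc1)S(=O)(=O)C(F)(F)F)C(F)(F)F
Why: Kinetic deprotonation at the doubly activated C5 methylene (α to the ketone and allylic) gives the extended dienolate, and O-sulfonylation (enol triflate formation) fixes C5=C6 in conjugation with C3=C4; the hindered, less acidic C7–H should stay untouched, so the acetonide survives.

Step 8
Reactants: 12 (1R,7R)-4-ethyl-1,7-(isopropylidenedioxy)cyclohepta-3,5-dien-6-yl trifluoromethanesulfonate; 13 ethylmagnesium bromide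
Product: 14 (1R,7S)-4,6-diethylcyclohepta-3,5-diene-1,7-diol acetonide (target numbering)
Conditions: Fe(acac)3 (5 mol%), THF/NMP, −30 °C
Reagents that add atoms: none
Why: Iron-catalysed Kumada-type cross-coupling of an alkenyl triflate with an alkyl Grignard reagent replaces the triflate by the C6 ethyl group at low temperature, where the acetal and the diene are inert.

Step 9
Reactants: 14 (1R,7S)-4,6-diethylcyclohepta-3,5-diene-1,7-diol acetonide
Product: 15 (1R,2R,3R,5R)-1,9-diethyl-6,7-dioxabicyclo[3.2.2]non-8-ene-2,3-diol acetonide (bridgeheads are C6 and C3 of the target; peroxide bridge opposite the acetonide)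
Conditions: O2, meso-tetraphenylporphyrin (cat.), white LED, CH2Cl2, −40 °C
Reagents that add atoms: oxygen, O=O
Why: Singlet oxygen, generated by energy transfer from the excited porphyrin, adds to C3 and C6 in a concerted suprafacial [4+2] cycloaddition, the reaction type known from the dye-sensitised photooxygenation of cyclohexa-1,3-dienes and cyclohepta-1,3-dienes to bicyclic endoperoxides. The 1,2-dioxane ring (O1, O2, C3–C6) closes by the cycloaddition itself, both C–O bonds forming in one event across the ring-held s-cis diene, and it appears as the boat of a 6,7-dioxabicyclo[3.2.2]non-8-ene. The new stereocentres C3 and C6 are set together by the face of attack, which the cis-fused dioxolane on C1/C7 should direct to the opposite face through steric shielding and lone-pair repulsion by the allylic C7 oxygen. The carbon bridge C2–C1–C7 then holds the C2 arm and C7 on one face of the dioxane, which is the cis C3/C6 relation of the target. The step needs this anti facial selectivity, secured by the acetonide, and cycloaddition in preference to the ene reaction at the ethyl CH2 groups, C2–H and C7–H, which the planar cisoid diene should secure because [4+2] is normally its faster channel, helped by low temperature in an aprotic solvent.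

Step 10
Reactants: 15 (1R,2R,3R,5R)-1,9-diethyl-6,7-dioxabicyclo[3.2.2]non-8-ene-2,3-diol acetonide
Product: 16 (1R,2R,3R,5R,9R)-1,9-diethyl-6,7-dioxabicyclo[3.2.2]nonane-2,3-diol acetonide
Conditions: KO2CN=NCO2K (large excess, in portions), AcOH, MeOH/CH2Cl2, 0 °C to rt
Reagents that add atoms: none
Why: Diimide reduction transfers two hydrogens syn to the strained bridge alkene without touching the O–O bond, from the face flanked by the peroxide bridge because the acetonide oxygens cover the other face, so the C4 ethyl group is pushed toward the carbon bridge and C4 is set (R), cis to the C2 arm and to C7.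

Step 11
Reactants: 16 (1R,2R,3R,5R,9R)-1,9-diethyl-6,7-dioxabicyclo[3.2.2]nonane-2,3-diol acetonide
Product: 17 (1R,2R,3R,5R,9R)-1,9-diethyl-6,7-dioxabicyclo[3.2.2]nonane-2,3-diol (hydroxyls on C7 and C1 of the target)
Conditions: AcOH/H2O (4:1), 45 °C
Reagents that add atoms: none
Why: Acid-catalysed acetal hydrolysis frees the cis-diol; a dialkyl peroxide without an α-heteroatom should tolerate dilute protic acid, and no stereocentre is involved.

Step 12
Reactants: 17 (1R,2R,3R,5R,9R)-1,9-diethyl-6,7-dioxabicyclo[3.2.2]nonane-2,3-diol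
Product: 18 (1R,2S,5R,9R)-1,9-diethyl-2-hydroxy-6,7-dioxabicyclo[3.2.2]nonan-3-one (C1 ketone and C7 hydroxyl of the target)
Conditions: IBX (1.2 equiv), DMSO, rt
Reagents that add atoms: none
Why: IBX oxidises vicinal diols to α-hydroxy ketones without C–C cleavage, and it should choose the C1 hydroxyl, which sits next to the C2 methylene, over the C7 hydroxyl, which is neopentylic to the fully substituted bridgehead C6 and inductively deactivated by the peroxide oxygen there; C7 keeps its configuration.

Step 13
Reactants: 18 (1R,2S,5R,9R)-1,9-diethyl-2-hydroxy-6,7-dioxabicyclo[3.2.2]nonan-3-one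
Product: 19 methyl 2-[(3R,4R,6R)-4,6-diethyl-6-formyl-1,2-dioxan-3-yl]acetate
Conditions: Pb(OAc)4, MeOH/CH2Cl2 (1:1), 0 °C
Reagents that add atoms: methanol, CO
Why: Criegee-type cleavage of an α-hydroxy ketone by lead tetraacetate in methanol breaks the C1–C7 bond and delivers the ketone carbon C1 as methyl ester and the carbinol carbon C7 as aldehyde, which opens the sacrificial carbocycle and leaves the monocyclic dioxane with C3, C4 and C6 unchanged.

Step 14
Reactants: 20 (E)-pent-2-enal; 13 ethylmagnesium bromide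
Product: 21 rac-(E)-hept-4-en-3-ol
Conditions: Et2O, −78 to 0 °C; aq. NH4Cl
Reagents that add atoms: none
Why: Grignard 1,2-addition to the enal gives the racemic secondary allylic alcohol that holds the carbons of C10 to C14 and the C10 ethyl group.

Step 15
Reactants: 21 rac-(E)-hept-4-en-3-ol
Product: 22 (3R,4E)-hept-4-en-3-ol
Conditions: Ti(OiPr)4 (0.1 equiv), L-(+)-diisopropyl tartrate (0.15 equiv), t-BuOOH (0.6 equiv), 4 Å MS, CH2Cl2, −20 °C
Reagents that add atoms: none
Why: In the Sharpless kinetic resolution with the L-(+)-tartrate ligand the (S)-alcohol is epoxidised much faster, so the (R)-alcohol should be recovered in high enantiomeric purity past half conversion and separated from the epoxy alcohol by chromatography.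

Step 16
Reactants: 22 (3R,4E)-hept-4-en-3-ol; 23 triethyl orthoacetate
Product: 25 ethyl (3R,4E)-3-ethylhept-4-enoate, via mixed ketene acetal 24 (not isolated)
Conditions: EtCO2H (cat.), 140 °C, EtOH distilled off
Reagents that add atoms: none
Why: In the Johnson–Claisen rearrangement the ketene acetal reorganises by a [3,3]-sigmatropic shift through a chair with the carbinol ethyl group equatorial, which transfers the carbinol chirality to C10 (R), creates the E C11=C12 bond and adds C8 and C9.

Step 17
Reactants: 25 ethyl (3R,4E)-3-ethylhept-4-enoate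
Product: 26 (3R,4E)-3-ethylhept-4-en-1-ol
Conditions: LiAlH4, Et2O, 0 °C
Reagents that add atoms: none
Why: Hydride reduction of the ester to the primary alcohol at C8 leaves the isolated alkene and the C10 centre unchanged.

Step 18
Reactants: 26 (3R,4E)-3-ethylhept-4-en-1-ol
Product: 27 (3E,5R)-5-ethyl-7-iodohept-3-ene
Conditions: I2, PPh3, imidazole, CH2Cl2, 0 °C to rt
Reagents that add atoms: iodine, II
Why: Appel-type iodination converts the primary alcohol into the iodide by SN2 displacement of the alkoxyphosphonium group, remote from the stereocentre.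

Step 19
Reactants: 27 (3E,5R)-5-ethyl-7-iodohept-3-ene
Product: 28 [(3R,4E)-3-ethylhept-4-en-1-yl]triphenylphosphonium iodide
Conditions: PPh3, MeCN, 80 °C
Reagents that add atoms: triphenylphosphine, c1ccc(cc1)P(c1ccccc1)c1ccccc1
Why: SN2 quaternisation of triphenylphosphine by the unhindered primary iodide gives the phosphonium salt that carries C8 to C14.

Step 20
Reactants: 19 methyl 2-[(3R,4R,6R)-4,6-diethyl-6-formyl-1,2-dioxan-3-yl]acetate; 28 [(3R,4E)-3-ethylhept-4-en-1-yl]triphenylphosphonium iodide
Product: 32 methyl 2-[(3R,4R,6R)-4,6-diethyl-6-[(1Z,4R,5E)-4-ethyl-2-iodoocta-1,5-dien-1-yl]-1,2-dioxan-3-yl]acetate, via phosphonium ylide 29 (not isolated), via α-iodophosphonium iodide 30 (not isolated), via α-iodo ylide 31 (not isolated)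
Conditions: 28, n-BuLi, THF, 0 °C to rt; I2, −78 °C; NaN(SiMe3)2, −78 to −20 °C; then 19, −78 to −20 °C
Reagents that add atoms: iodine, II
Why: Wittig olefination with an α-iodoalkylidene phosphorane (Stork–Zhao type) should place iodine cis to C6 under kinetic control, so C9 is already trans to C6 as the target requires, while the non-enolisable aldehyde and the weakly basic ylide leave the ester next to the peroxide alone.

Step 21
Reactants: 32 methyl 2-[(3R,4R,6R)-4,6-diethyl-6-[(1Z,4R,5E)-4-ethyl-2-iodoocta-1,5-dien-1-yl]-1,2-dioxan-3-yl]acetate; 33 methylzinc chloride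
Product: 34 methyl 2-[(3R,4R,6R)-4,6-diethyl-6-[(1E,4R,5E)-4-ethyl-2-methylocta-1,5-dien-1-yl]-1,2-dioxan-3-yl]acetate
Conditions: Pd(PPh3)4 (5 mol%), THF, 0 °C to rt
Reagents that add atoms: none
Why: Negishi cross-coupling at zerovalent palladium replaces iodine by methyl with retention of alkene geometry and so gives the E C7=C8 bond; the organozinc reagent should be mild enough for the ester and the dialkyl peroxide.

Step 22
Reactants: 34 methyl 2-[(3R,4R,6R)-4,6-diethyl-6-[(1E,4R,5E)-4-ethyl-2-methylocta-1,5-dien-1-yl]-1,2-dioxan-3-yl]acetate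
Product: 35 2-[(3R,4R,6R)-4,6-diethyl-6-[(1E,4R,5E)-4-ethyl-2-methylocta-1,5-dien-1-yl]-1,2-dioxan-3-yl]acetic acid
Conditions: LiOH·H2O, THF/H2O (3:1), 0 °C; then 1 M HCl to pH 3
Reagents that add atoms: lithium hydroxide, [Li+].[OH-]
Why: In this saponification hydroxide should add to the ester carbonyl faster than it removes a C2 proton, so the peroxide is not expelled and the acid is released without change at C3, C4, C6 or C10.

Compound list
1 | 2-deoxy-L-ribose, (3R,4S)-3,4,5-trihydroxypentanal | O=CC[C@@H](O)[C@@H](O)CO | starting material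
2 | 2-deoxy-3,4-O-isopropylidene-L-erythro-pentopyranose (lactol, both anomers) | OC1C[C@H]2OC(C)(C)O[C@H]2CO1 | intermediate
3 | 2-[(4R,5S)-5-(hydroxymethyl)-2,2-dimethyl-1,3-dioxolan-4-yl]acetaldehyde (open-chain form of 2, not isolated) | O=CC[C@H]1OC(C)(C)O[C@H]1CO | intermediate
4 | [(4S,5R)-5-allyl-2,2-dimethyl-1,3-dioxolan-4-yl]methanol | C=CC[C@H]1OC(C)(C)O[C@H]1CO | intermediate
5 | (4R,5R)-5-allyl-2,2-dimethyl-1,3-dioxolane-4-carbaldehyde | C=CC[C@H]1OC(C)(C)O[C@H]1C=O | intermediate
6 | 2-(bromomethyl)but-1-ene | C=C(CC)CBr | starting material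
7 | (2-methylidenebutyl)zinc bromide (not isolated) | C=C(CC)C[Zn]Br | intermediate
8 | 1-[(4S,5R)-5-allyl-2,2-dimethyl-1,3-dioxolan-4-yl]-3-methylidenepentan-1-ol (both carbinol epimers) | C=CC[C@H]1OC(C)(C)O[C@H]1C(O)CC(=C)CC | intermediate
9 | (1R,7S)-4-ethylcyclohept-3-ene-1,6,7-triol 1,7-acetonide (target numbering, both C6 epimers) | OC1CC(CC)=CC[C@H]2OC(C)(C)O[C@@H]12 | intermediate
10 | (1R,7R)-4-ethyl-1,7-(isopropylidenedioxy)cyclohept-3-en-6-one (target numbering) | O=C1CC(CC)=CC[C@H]2OC(C)(C)O[C@@H]12 | intermediate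
11 | potassium dienolate of 10, O–C6=C5–C4=C3 (not isolated) | [K+].[O-]C1=CC(CC)=CC[C@H]2OC(C)(C)O[C@@H]12 | intermediate
12 | (1R,7R)-4-ethyl-1,7-(isopropylidenedioxy)cyclohepta-3,5-dien-6-yl trifluoromethanesulfonate (target numbering) | O=S(=O)(OC1=CC(CC)=CC[C@H]2OC(C)(C)O[C@@H]12)C(F)(F)F | intermediate
13 | ethylmagnesium bromide | CC[Mg]Br | starting material
14 | (1R,7S)-4,6-diethylcyclohepta-3,5-diene-1,7-diol acetonide (target numbering) | CCC1=CC(CC)=CC[C@H]2OC(C)(C)O[C@@H]12 | intermediate
15 | (1R,2R,3R,5R)-1,9-diethyl-6,7-dioxabicyclo[3.2.2]non-8-ene-2,3-diol acetonide | CC[C@]12C=C(CC)[C@H](OO1)C[C@H]3OC(C)(C)O[C@@H]23 | intermediate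
16 | (1R,2R,3R,5R,9R)-1,9-diethyl-6,7-dioxabicyclo[3.2.2]nonane-2,3-diol acetonide | CC[C@]12C[C@@H](CC)[C@H](OO1)C[C@H]3OC(C)(C)O[C@@H]23 | intermediate
17 | (1R,2R,3R,5R,9R)-1,9-diethyl-6,7-dioxabicyclo[3.2.2]nonane-2,3-diol | CC[C@]12C[C@@H](CC)[C@H](OO1)C[C@@H](O)[C@H]2O | intermediate
18 | (1R,2S,5R,9R)-1,9-diethyl-2-hydroxy-6,7-dioxabicyclo[3.2.2]nonan-3-one | CC[C@]12C[C@@H](CC)[C@H](OO1)CC(=O)[C@H]2O | intermediate
19 | methyl 2-[(3R,4R,6R)-4,6-diethyl-6-formyl-1,2-dioxan-3-yl]acetate | O=C[C@@]1(CC)C[C@@H](CC)[C@@H](CC(=O)OC)OO1 | intermediate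
20 | (E)-pent-2-enal | CC/C=C/C=O | starting material
21 | rac-(E)-hept-4-en-3-ol | CC/C=C/C(O)CC | intermediate
22 | (3R,4E)-hept-4-en-3-ol | CC/C=C/[C@H](O)CC | intermediate
23 | triethyl orthoacetate | CCOC(C)(OCC)OCC | starting material
24 | 1-ethoxy-1-[(3R,4E)-hept-4-en-3-yloxy]ethene (not isolated) | CC/C=C/[C@H](OC(=C)OCC)CC | intermediate
25 | ethyl (3R,4E)-3-ethylhept-4-enoate | CC/C=C/[C@H](CC)CC(=O)OCC | intermediate
26 | (3R,4E)-3-ethylhept-4-en-1-ol | CC/C=C/[C@H](CC)CCO | intermediate
27 | (3E,5R)-5-ethyl-7-iodohept-3-ene | CC/C=C/[C@H](CC)CCI | intermediate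
28 | [(3R,4E)-3-ethylhept-4-en-1-yl]triphenylphosphonium iodide | CC/C=C/[C@H](CC)CC[P+](c1ccccc1)(c1ccccc1)c1ccccc1.[I-] | intermediate
29 | [(3R,4E)-3-ethylhept-4-en-1-ylidene]triphenylphosphorane (not isolated) | CC/C=C/[C@H](CC)CC=P(c1ccccc1)(c1ccccc1)c1ccccc1 | intermediate
30 | [(3R,4E)-3-ethyl-1-iodohept-4-en-1-yl]triphenylphosphonium iodide (both C8 epimers, not isolated) | CC/C=C/[C@H](CC)CC(I)[P+](c1ccccc1)(c1ccccc1)c1ccccc1.[I-] | intermediate
31 | [(3R,4E)-3-ethyl-1-iodohept-4-en-1-ylidene]triphenylphosphorane (not isolated) | CC/C=C/[C@H](CC)CC(I)=P(c1ccccc1)(c1ccccc1)c1ccccc1 | intermediate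
32 | methyl 2-[(3R,4R,6R)-4,6-diethyl-6-[(1Z,4R,5E)-4-ethyl-2-iodoocta-1,5-dien-1-yl]-1,2-dioxan-3-yl]acetate | CC/C=C/[C@H](CC)C/C(I)=C/[C@@]1(CC)C[C@@H](CC)[C@@H](CC(=O)OC)OO1 | intermediate
33 | methylzinc chloride | C[Zn]Cl | starting material
34 | methyl 2-[(3R,4R,6R)-4,6-diethyl-6-[(1E,4R,5E)-4-ethyl-2-methylocta-1,5-dien-1-yl]-1,2-dioxan-3-yl]acetate | CC/C=C/[C@H](CC)C/C(C)=C/[C@@]1(CC)C[C@@H](CC)[C@@H](CC(=O)OC)OO1 | intermediate
35 | 2-[(3R,4R,6R)-4,6-diethyl-6-[(1E,4R,5E)-4-ethyl-2-methylocta-1,5-dien-1-yl]-1,2-dioxan-3-yl]acetic acid | CC/C=C/[C@H](CC)C/C(C)=C/[C@@]1(CC)C[C@@H](CC)[C@@H](CC(=O)O)OO1 | target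

Total step count: 22. Longest linear sequence: 16 steps (steps 1 to 13, then 20 to 22); the side chain takes steps 14 to 19.

Steps most likely to fail

Step 9. The ene pathway (hydrogen abstraction from the ethyl CH2 groups, C2–H or C7–H, leading to allylic hydroperoxides) may outrun the cycloaddition, or oxygen may approach on the acetonide face. The fallback sets out from diene 14 and avoids singlet oxygen altogether: catalytic tris(4-bromophenyl)aminium hexachloroantimonate under ground-state O2 in CH2Cl2 at −78 °C oxygenates 1,3-dienes to endoperoxides through a radical-cation chain that has no ene channel. It should form the same endoperoxide and comes back to the route at 15; no new compound is made (F0).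

Step 12. Regiocontrol may be lost: oxidation at the C7 carbinol, or at both hydroxyls, would give step 13 the wrong ends. The fallback sets out from diol 17 and fixes the regiochemistry with protecting groups. Et3SiCl and imidazole at −20 °C should silylate the less hindered C1 hydroxyl to give (1R,2R,3R,5R,9R)-1,9-diethyl-3-(triethylsilyloxy)-6,7-dioxabicyclo[3.2.2]nonan-2-ol F1, whose regiochemistry can be checked before going on. t-BuMe2SiOTf and 2,6-lutidine then cap the C7 hydroxyl to give the bis-silyl ether F2. PPTS in MeOH removes only the triethylsilyl group to give the C7-silylated C1 alcohol F3. Dess–Martin oxidation gives the C7-silylated C1 ketone F4, and HF·pyridine frees the C7 hydroxyl, which comes back to the route at 18.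

Step 20. The bulky α-iodo ylide may add too slowly to the aldehyde on the fully substituted C6, so that proton transfer (iodine-free alkene) and erosion of the Z geometry compete. The fallback sets out from alcohol 26 and aldehyde 19 and builds the C7=C8 bond with its methyl group in one Julia–Kocienski olefination. Mitsunobu reaction of 26 with 1-phenyl-1H-tetrazole-5-thiol gives 5-{[(3R,4E)-3-ethylhept-4-en-1-yl]sulfanyl}-1-phenyl-1H-tetrazole F5. Oxidation with H2O2 and catalytic (NH4)6Mo7O24 gives the sulfone F6. Methylation (KN(SiMe3)2, MeI, −78 °C) gives 5-{[(4R,5E)-4-ethyloct-5-en-2-yl]sulfonyl}-1-phenyl-1H-tetrazole F7. Its potassium derivative is then condensed with 19 in DME at −60 °C to rt, and the E isomer is separated on silver nitrate-impregnated silica. This comes back to the route at 34, so step 21 is not needed.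

Further compounds
F0 | step 9 | none | none
F1 | step 12 | (1R,2R,3R,5R,9R)-1,9-diethyl-3-(triethylsilyloxy)-6,7-dioxabicyclo[3.2.2]nonan-2-ol | CC[C@]12C[C@@H](CC)[C@H](OO1)C[C@@H](O[Si](CC)(CC)CC)[C@H]2O
F2 | step 12 | (1R,2R,3R,5R,9R)-2-(tert-butyldimethylsilyloxy)-1,9-diethyl-3-(triethylsilyloxy)-6,7-dioxabicyclo[3.2.2]nonane | CC[C@]12C[C@@H](CC)[C@H](OO1)C[C@@H](O[Si](CC)(CC)CC)[C@H]2O[Si](C)(C)C(C)(C)C
F3 | step 12 | (1R,2R,3R,5R,9R)-2-(tert-butyldimethylsilyloxy)-1,9-diethyl-6,7-dioxabicyclo[3.2.2]nonan-3-ol | CC[C@]12C[C@@H](CC)[C@H](OO1)C[C@@H](O)[C@H]2O[Si](C)(C)C(C)(C)C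
F4 | step 12 | 2-(tert-butyldimethylsilyloxy)-1,9-diethyl-6,7-dioxabicyclo[3.2.2]nonan-3-one (configuration as in 18) | CC[C@]12C[C@@H](CC)[C@H](OO1)CC(=O)[C@H]2O[Si](C)(C)C(C)(C)C
F5 | step 20 | 5-{[(3R,4E)-3-ethylhept-4-en-1-yl]sulfanyl}-1-phenyl-1H-tetrazole | CC/C=C/[C@H](CC)CCSc1nnnn1-c1ccccc1
F6 | step 20 | 5-{[(3R,4E)-3-ethylhept-4-en-1-yl]sulfonyl}-1-phenyl-1H-tetrazole | CC/C=C/[C@H](CC)CCS(=O)(=O)c1nnnn1-c1ccccc1
F7 | step 20 | 5-{[(4R,5E)-4-ethyloct-5-en-2-yl]sulfonyl}-1-phenyl-1H-tetrazole (both C2 epimers) | CC/C=C/[C@H](CC)CC(C)S(=O)(=O)c1nnnn1-c1ccccc1
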